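The runs come from a simulation for substances that don't exist; scatter was added.

If a free monomer leaves its free form, I ask where it ends: counted in chains, or somewhere else. The answer for a flask is then two numbers multiplied: the part of the free monomer used by the asked time, and the chance that a used one is counted in chains.

| flask | free monomer | initiator | temperature | remark | time |
|---|---|---|---|---|---|
| amber | 0.12 M | 1.1 mM | 1 °C | run made earlier |  |
| violet | 0.46 M | 1.1 mM | 15 °C | run made earlier |  |
| grey | 0.23 M | 2.2 mM | 1 °C | run made earlier |  |
| dawn | 0.23 M | 1.1 mM | 20 °C |  | 25 h |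
| summer | 0.23 M | 1.1 mM | −5 °C |  | 25 h |

| run | time / h | monomer in chains / % | free monomer / % |
|---|---|---|---|
| amber | 10.0 | 7.4 | 84.7 |
| amber | 20.0 | 14.6 | 70.6 |
| amber | 30.0 | 20.0 | 59.6 |
| amber | 40.0 | 21.8 | 48.7 |
| violet | 4.00 | 12.3 | 74.2 |
| violet | 8.00 | 19.0 | 56.9 |
| violet | 12.0 | 27.0 | 41.8 |
| violet | 15.0 | 29.6 | 35.2 |
| grey | 5.00 | 5.0 | 88.6 |
| grey | 12.0 | 11.3 | 75.2 |
| grey | 25.0 | 21.8 | 54.4 |
| grey | 40.0 | 29.2 | 39.9 |

(each reading ± 1 percentage point)

1. the best flask by amount of monomer in chains, in percent of the free monomer charged; "all alike" if 1.5 percentage points covers them all (dawn / summer / all alike)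
2. amount of monomer in chains at the end, in percent of the free monomer charged, dawn
3. amount of monomer in chains at the end, in percent of the free monomer charged, summer

- the earlier runs were read with a standard deviation of 1 percentage point
- a reading or a percentage of monomer in chains counts all its forms, free or not
- a reading of free monomer is of its free form alone

Which of the two must I know well? I get the part used from the rate constant of the fall of free monomer, which I treat as pseudo-first-order. Amber and violet carry 1.1 mM of initiator, as dawn and summer do, but they differ in free monomer as well as in temperature, so I assume that the rate constant does not depend on the free monomer charged and read their last readings as a temperature step: 0.0180 h⁻¹ at 1 °C and 0.0696 h⁻¹ at 15 °C. Carrying the same factor per degree onward gives 0.113 h⁻¹ for dawn and 0.0101 h⁻¹ for summer, so the parts used are 94.0 % and 22.3 %. A rate constant too low by a factor 2 would shift dawn's part used to 99.6 % but summer's to 39.6 %, so my summer figure leans harder on the temperature step than my dawn figure does. An error in the chance passes in equal proportion to dawn and summer, so for dawn the chance is the number to know well.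

At the last readings, the part of the used free monomer counted as monomer in chains is 42.5 % in amber, 45.7 % in violet and 48.6 % in grey. With readings scattered by 1 percentage point, I trust no trend and take the mean, 45.6 %, as the chain share. I commit to 42.9 % for dawn and 10.1 % for summer, dawn ahead by 33 points against a margin of 1.5 points.

The forecast says dawn, with 43 % for dawn and 9.3 % for summer, holding that “about 47% of the monomer consumed appears in chains”. It agrees with me on the best flask, and my summer figure stands above its own.

The flask gives dawn: 44.4 % for dawn and 9.57 % for summer. At the end of dawn, idle adduct holds 67.8 % of the free monomer charged and dormant form 10.7 %, and each idle adduct holds two charged units, one of them counted in chains. With 11 % of free monomer left in dawn, my chain share gives 40.6 %, below the result.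

    initiator → 2 initiating radical (k = 2.98 × 10⁻⁴ min⁻¹, Ea = 103 kJ mol⁻¹)
    free monomer + initiating radical → growing radical + monomer in chains (k = 2.38 × 10⁵ M⁻¹ s⁻¹, Ea = 19.0 kJ mol⁻¹)
    free monomer + growing radical → monomer in chains + growing radical, rate k3*[growing radical]*[free monomer] (k = 4.34 × 10⁵ M⁻¹ min⁻¹, Ea = 19.0 kJ mol⁻¹)
    2 growing radical → dead chain (k = 1.30 × 10⁹ M⁻¹ s⁻¹, Ea = 9.00 kJ mol⁻¹)
    free monomer + monomer in chains ⇌ idle adduct, settled at all times (K = 128 M⁻¹, ΔH = −62.0 kJ mol⁻¹)
    free monomer ⇌ dormant form (K = 6.70, k = 2.09 × 10⁻⁴ min⁻¹, Ea = 92.0 kJ mol⁻¹, ΔH = −30.0 kJ mol⁻¹)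
    (constants at 20 °C)

The neighbour flask, like dawn but with 6.6 × 10⁻⁴ M of initiator, keeps 15 % of its free monomer, so the chain share gives 38.8 %. The simulation gives 39.8 %.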